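**Retrosynthetic overview**
- Feature: ring A is a hexasubstituted resorcylate whose C3 and C5 each carry the CH2 of a prenyl group. In the 6-phenethyl resorcylate these are the only ring-A carbons still bearing hydrogen, and both lie ortho/para to the C2 and C4 oxygens, so bromine can be placed there and nowhere else.
- The two phenols are unmasked last from aryl acetates. Before that, both C(aryl)–CH2(prenyl) bonds are cut at once, back to the 3,5-dibromo diacetate and two equivalents of tributyl(prenyl)stannane (twofold Stille coupling).
- The dibromo diacetate goes back through acetylation, dibromination, methyl ester formation and ortho-carboxylation to 5-(2-phenylethyl)resorcinol.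
- The C6 side chain is cut at its CH2–CH2 bond (Wittig olefination, then hydrogenation) to 3,5-dimethoxybenzaldehyde and benzyltriphenylphosphonium chloride.
- No ring is formed in the route: ring A arrives with the aldehyde and ring B (the phenyl ring) with the phosphonium salt.

Key step: step 8

Assumption: ring A keeps the numbering of the target throughout (C1 ester-bearing, C2 and C4 oxygen-bearing, C6 phenethyl-bearing), and where a twofold step passes through a singly reacted species the more likely regioisomer is numbered, its alternative converging on the same product.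

**Step 1**
Reactants: 1 3,5-dimethoxybenzaldehyde; 2 benzyltriphenylphosphonium chloride
Product: 4 3,5-dimethoxystilbene (E/Z mixture), via ylide Ph3P=CHPh 3 (not isolated)
Conditions: KOtBu, THF, 0 °C → rt
Reagents that add atoms: none
Why: Wittig olefination: KOtBu turns 2 into the semi-stabilised benzylide 3, which adds to the unhindered aromatic aldehyde and collapses through the oxaphosphetane to the C=C bond, and the mixed alkene geometry does not matter because step 2 saturates this bond.

**Step 2**
Reactants: 4 3,5-dimethoxystilbene (E/Z mixture)
Product: 5 1,3-dimethoxy-5-(2-phenylethyl)benzene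
Conditions: H2 (1 atm), 10% Pd/C, EtOAc, rt
Reagents that add atoms: none
Why: Heterogeneous catalytic hydrogenation saturates the conjugated disubstituted alkene of either isomer under conditions that leave both arene rings and the aryl methyl ethers untouched.

**Step 3**
Reactants: 5 1,3-dimethoxy-5-(2-phenylethyl)benzene
Product: 8 5-(2-phenylethyl)benzene-1,3-diol, via mono(dibromoboryl) ether 6 (not isolated), via bis(dibromoboryl) ether 7 (not isolated)
Conditions: BBr3 (3 equiv), CH2Cl2, −78 °C → rt; then H2O, 0 °C
Reagents that add atoms: none
Why: Lewis-acid cleavage of aryl methyl ethers: BBr3 binds each methoxy oxygen, bromide removes the methyl group by SN2 attack (6, then 7), and water hydrolyses the B–O bonds of 7 to the free resorcinol, the hydrocarbon side chain being inert.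

**Step 4**
Reactants: 8 5-(2-phenylethyl)benzene-1,3-diol
Product: 10 2,4-dihydroxy-6-(2-phenylethyl)benzoic acid, via magnesium chelate 9 (not isolated)
Conditions: CH3OMgOCO2CH3 (2 M in DMF, excess), 120 °C, N2; then cold 1 M HCl
Reagents that add atoms: methyl magnesium carbonate, COC(=O)O[Mg]OC
Why: Ortho-carboxylation of a phenol with methyl magnesium carbonate (a Kolbe–Schmitt-type reaction): CO2 is delivered reversibly to a carbon next to a magnesium phenoxide and the product is held as the six-membered magnesium salicylate chelate 9, which with 5-alkylresorcinols settles at the carbon ortho to one oxygen and para to the other, next to the side chain, as is known for 5-pentylresorcinol.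

**Step 5**
Reactants: 10 2,4-dihydroxy-6-(2-phenylethyl)benzoic acid
Product: 12 methyl 2,4-dihydroxy-6-(2-phenylethyl)benzoate, via potassium carboxylate 11 (not isolated)
Conditions: KHCO3 (1.2 equiv), MeI (1.1 equiv), DMF, rt
Reagents that add atoms: iodomethane, CI
Why: Carboxylate O-alkylation (SN2 on MeI): KHCO3 is basic enough to ionise only the carboxylic acid and not the phenols, so methylation should stop at the ester, and the non-acidic medium at room temperature avoids decarboxylation of the resorcylic acid.

**Step 6**
Reactants: 12 methyl 2,4-dihydroxy-6-(2-phenylethyl)benzoate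
Product: 14 methyl 3,5-dibromo-2,4-dihydroxy-6-(2-phenylethyl)benzoate, via 5-bromo resorcylate 13 (not isolated)
Conditions: NBS (2.1 equiv), MeCN, 0 °C → rt, dark
Reagents that add atoms: N-bromosuccinimide, O=C1CCC(=O)N1Br
Why: Electrophilic aromatic bromination: C3 and C5 are the only ring-A carbons that still carry hydrogen and both are ortho/para to the two hydroxyls, whereas ring B is unactivated and the benzylic CH2 groups are safe under ionic conditions in the dark.

**Step 7**
Reactants: 14 methyl 3,5-dibromo-2,4-dihydroxy-6-(2-phenylethyl)benzoate
Product: 16 methyl 2,4-diacetoxy-3,5-dibromo-6-(2-phenylethyl)benzoate, via 4-O-acetate 15 (not isolated)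
Conditions: Ac2O (4 equiv), pyridine, DMAP (cat.), CH2Cl2, rt
Reagents that add atoms: acetic anhydride, CC(=O)OC(C)=O
Why: DMAP-catalysed O-acylation: the free C4 phenol is acetylated first and the hydrogen-bonded C2 phenol follows with excess acylating agent, which masks both acidic O–H groups and lowers the electron density of ring A ahead of the oxidative addition.

**Step 8**
Reactants: 16 methyl 2,4-diacetoxy-3,5-dibromo-6-(2-phenylethyl)benzoate; 17 tributyl(3-methylbut-2-en-1-yl)stannane (3 equiv supplied, two consumed)
Product: 19 methyl 2,4-diacetoxy-3,5-bis(3-methylbut-2-en-1-yl)-6-(2-phenylethyl)benzoate, via 3-prenyl 5-bromide 18 (not isolated)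
Conditions: Pd(PPh3)4 (10 mol %), anhydrous degassed DMF, 100 °C, Ar, no base or salt additive
Reagents that add atoms: none
Why: The Stille cycle runs twice: zerovalent palladium inserts first into the C3–Br bond (less crowded and more electron-poor, with only two acetoxy oxygens beside it) and then into the C5–Br bond of 18, the prenyl group passes from tin to palladium, and the aryl(prenyl)palladium species reductively eliminates to make the C3–CH2 and C5–CH2 bonds. The closest known reaction type is the coupling of aryl bromides with allyl- and prenyltributylstannanes under Pd(PPh3)4 in hot DMF. No ring closes and no stereocentre is created. The step needs the linear prenyl and not the 1,1-dimethylallyl isomer: whichever allyl terminus first reaches palladium, the σ- and η3-allyl forms interconvert, and C–C bond formation should take place at the CH2 terminus because the CMe2 terminus cannot approach an aryl carbon that carries two ortho substituents. Site selectivity is fixed in advance by the two bromines, and the acetates keep acidic O–H away from the arylpalladium species and ease oxidative addition. Leaving out any base shuts off concerted metalation–deprotonation of ring B by palladium at C5 (which would close a 9,10-dihydrophenanthrene), and the neutral medium spares the methyl ester and gives no acid to cyclise a prenyl group onto oxygen.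

**Step 9**
Reactants: 19 methyl 2,4-diacetoxy-3,5-bis(3-methylbut-2-en-1-yl)-6-(2-phenylethyl)benzoate
Product: 22 methyl 2,4-dihydroxy-3,5-bis(3-methylbut-2-en-1-yl)-6-(2-phenylethyl)benzoate (target), via 2-O-acetate 20 (not isolated), via dipotassium bis(phenoxide) 21 (not isolated)
Conditions: K2CO3 (2.5 equiv), MeOH, 0 °C → rt, Ar; then sat. aq. NH4Cl
Reagents that add atoms: none
Why: Base-mediated methanolysis (transesterification) of aryl acetates: methoxide attacks the acetyl carbonyls and expels the phenoxides, exchange at the hindered methyl ester is degenerate in methanol, and the buffered NH4Cl quench protonates 21 without the acidity that would close an ortho-prenyl phenol to a chroman.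

**Compound list**
1 | 3,5-dimethoxybenzaldehyde | COc1cc(C=O)cc(OC)c1 | starting material
2 | benzyltriphenylphosphonium chloride | [Cl-].c1ccccc1C[P+](c1ccccc1)(c1ccccc1)c1ccccc1 | starting material
3 | benzylidenetriphenylphosphorane (not isolated) | c1ccccc1C=P(c1ccccc1)(c1ccccc1)c1ccccc1 | intermediate
4 | 3,5-dimethoxystilbene (E/Z mixture, geometry erased in step 2) | COc1cc(C=Cc2ccccc2)cc(OC)c1 | intermediate
5 | 1,3-dimethoxy-5-(2-phenylethyl)benzene | COc1cc(CCc2ccccc2)cc(OC)c1 | intermediate
6 | dibromo[3-methoxy-5-(2-phenylethyl)phenoxy]borane (not isolated) | COc1cc(CCc2ccccc2)cc(OB(Br)Br)c1 | intermediate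
7 | 1,3-bis(dibromoboryloxy)-5-(2-phenylethyl)benzene (not isolated) | BrB(Br)Oc1cc(CCc2ccccc2)cc(OB(Br)Br)c1 | intermediate
8 | 5-(2-phenylethyl)benzene-1,3-diol | Oc1cc(O)cc(CCc2ccccc2)c1 | intermediate
9 | magnesium 4-hydroxy-2-oxido-6-(2-phenylethyl)benzoate, six-membered chelate (not isolated) | O=C1O[Mg]Oc2cc(O)cc(CCc3ccccc3)c12 | intermediate
10 | 2,4-dihydroxy-6-(2-phenylethyl)benzoic acid | OC(=O)c1c(O)cc(O)cc1CCc1ccccc1 | intermediate
11 | potassium 2,4-dihydroxy-6-(2-phenylethyl)benzoate (not isolated) | [K+].[O-]C(=O)c1c(O)cc(O)cc1CCc1ccccc1 | intermediate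
12 | methyl 2,4-dihydroxy-6-(2-phenylethyl)benzoate | COC(=O)c1c(O)cc(O)cc1CCc1ccccc1 | intermediate
13 | methyl 5-bromo-2,4-dihydroxy-6-(2-phenylethyl)benzoate (not isolated) | COC(=O)c1c(O)cc(O)c(Br)c1CCc1ccccc1 | intermediate
14 | methyl 3,5-dibromo-2,4-dihydroxy-6-(2-phenylethyl)benzoate | COC(=O)c1c(O)c(Br)c(O)c(Br)c1CCc1ccccc1 | intermediate
15 | methyl 4-acetoxy-3,5-dibromo-2-hydroxy-6-(2-phenylethyl)benzoate (not isolated) | COC(=O)c1c(O)c(Br)c(OC(C)=O)c(Br)c1CCc1ccccc1 | intermediate
16 | methyl 2,4-diacetoxy-3,5-dibromo-6-(2-phenylethyl)benzoate | COC(=O)c1c(OC(C)=O)c(Br)c(OC(C)=O)c(Br)c1CCc1ccccc1 | intermediate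
17 | tributyl(3-methylbut-2-en-1-yl)stannane | CCCC[Sn](CCCC)(CCCC)CC=C(C)C | starting material
18 | methyl 2,4-diacetoxy-5-bromo-3-(3-methylbut-2-en-1-yl)-6-(2-phenylethyl)benzoate (not isolated) | COC(=O)c1c(OC(C)=O)c(CC=C(C)C)c(OC(C)=O)c(Br)c1CCc1ccccc1 | intermediate
19 | methyl 2,4-diacetoxy-3,5-bis(3-methylbut-2-en-1-yl)-6-(2-phenylethyl)benzoate | COC(=O)c1c(OC(C)=O)c(CC=C(C)C)c(OC(C)=O)c(CC=C(C)C)c1CCc1ccccc1 | intermediate
20 | methyl 2-acetoxy-4-hydroxy-3,5-bis(3-methylbut-2-en-1-yl)-6-(2-phenylethyl)benzoate (not isolated) | COC(=O)c1c(OC(C)=O)c(CC=C(C)C)c(O)c(CC=C(C)C)c1CCc1ccccc1 | intermediate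
21 | dipotassium bis(phenoxide) of 22 (not isolated) | COC(=O)c1c([O-])c(CC=C(C)C)c([O-])c(CC=C(C)C)c1CCc1ccccc1.[K+].[K+] | intermediate
22 | methyl 2,4-dihydroxy-3,5-bis(3-methylbut-2-en-1-yl)-6-(2-phenylethyl)benzoate | COC(=O)c1c(O)c(CC=C(C)C)c(O)c(CC=C(C)C)c1CCc1ccccc1 | target

**Step count**
Total step count: 9
Longest linear sequence: 9 steps (1 → 22)

**Steps most likely to fail**

1. Step 8.
   - Risk: oxidative addition at the doubly flanked C5–Br bond may be slow enough for hydrodebromination to compete. Part of the prenyl group may be delivered through its tertiary terminus. Palladium hydride may move the new double bonds into conjugation with ring A.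
   - Fallback: from 16, a twofold Stille coupling with allyltributylstannane under Pd(PPh3)4 in DMF would give methyl 2,4-diacetoxy-3,5-di(prop-2-en-1-yl)-6-(2-phenylethyl)benzoate F1. The small allyl group has two equivalent termini and transfers more readily. Olefin cross-metathesis of both terminal alkenes of F1 with excess 2-methylbut-2-ene and the second-generation Grubbs catalyst in CH2Cl2 at 40 °C then builds the two trisubstituted alkenes and comes back to the route at 19.

2. Step 4.
   - Risk: the reversible carboxylation may stop short of completion, may place the carboxyl group between the two hydroxyls, or may be undone by decarboxylation during the acidic work-up.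
   - Fallback: from 8, Vilsmeier–Haack formylation (POCl3, DMF, 0 °C → rt, then aqueous NaOAc) introduces the carbon irreversibly at the position ortho to one hydroxyl and para to the other, giving 2,4-dihydroxy-6-(2-phenylethyl)benzaldehyde F2. Lindgren–Pinnick oxidation of F2 (NaClO2, NaH2PO4, sulfamic acid as hypochlorite scavenger, aqueous THF, 0 °C) comes back to the route at 10.

3. Step 5.
   - Risk: the resorcylic acid may lose CO2 before it is alkylated, and the acidic C4 phenol may be O-methylated alongside the carboxylate.
   - Fallback: from 10, acetone with (CF3CO)2O in CF3CO2H (0 °C → rt) ties the carboxyl group and the C2 phenol together as 7-hydroxy-2,2-dimethyl-5-(2-phenylethyl)-4H-1,3-benzodioxin-4-one F3, an activated acyl derivative that cannot decarboxylate. Opening F3 with K2CO3 in MeOH forms the ester by acyl substitution, with no alkylating agent present, and comes back to the route at 12.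

**Further compounds**
F1 | step 8 | methyl 2,4-diacetoxy-3,5-di(prop-2-en-1-yl)-6-(2-phenylethyl)benzoate | COC(=O)c1c(OC(C)=O)c(CC=C)c(OC(C)=O)c(CC=C)c1CCc1ccccc1
F2 | step 4 | 2,4-dihydroxy-6-(2-phenylethyl)benzaldehyde | O=Cc1c(O)cc(O)cc1CCc1ccccc1
F3 | step 5 | 7-hydroxy-2,2-dimethyl-5-(2-phenylethyl)-4H-1,3-benzodioxin-4-one | CC1(C)OC(=O)c2c(CCc3ccccc3)cc(O)cc2O1
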